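**Strategy**

Everything rests on cutting the diaryl ether C–O bond between ring B and the oxygen on the para-phenylene ring C. In the target this oxygen sits on the ring B carbon next to the carbon bearing the free OH, so the bond can be made by oxidising a 4-alkyl-2,6-dibromophenol (ring B) and trapping it with a second phenol oxygen (ring C). One operation, Tl(NO3)3 oxidation followed by zinc reduction, forms this bond and closes the 18-membered ring. The precursor is an open-chain bis(bibenzyl): rings A and D already joined through oxygen, ring A masked as benzyl ether, ring B a 2,6-dibromophenol and ring C a 2,6-dichlorophenol.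

Key step: step 12

Remark: the Wittig steps give E/Z mixtures that converge in step 10, so the alkene geometry of 6, 9–12 and 15 is left open in the SMILES. Dienone 18 is racemic at its one sp3 carbon, which becomes sp2 again in the same step.

**Route**

Step 1
Reactants: 1 3-hydroxybenzyl alcohol
Product: 2 (3-hydroxybenzyl)triphenylphosphonium bromide
Conditions: PPh3·HBr, MeCN, reflux
Reagents that add atoms: triphenylphosphine hydrobromide, [Br-].c1ccc(cc1)[PH+](c1ccccc1)c1ccccc1
Why: Acid-promoted nucleophilic substitution of the benzylic hydroxyl by PPh3 (direct alcohol-to-phosphonium salt conversion) should give the salt without touching the phenol.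

Step 2
Reactants: 3 3,5-dichloro-4-hydroxybenzaldehyde
Product: 4 3,5-dichloro-4-(methoxymethoxy)benzaldehyde
Conditions: MOMCl, iPr2NEt, CH2Cl2, 0 °C → rt
Reagents that add atoms: chloromethyl methyl ether, COCCl
Why: O-alkylation of the acidic 2,6-dichlorophenol (MOM protection) keeps the aldehyde electrophilic for the Wittig step and leaves the ring D phenol as the only free phenol in the later Ullmann coupling.

Step 3
Reactants: 2 (3-hydroxybenzyl)triphenylphosphonium bromide; 4 3,5-dichloro-4-(methoxymethoxy)benzaldehyde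
Product: 6 3-{2-[3,5-dichloro-4-(methoxymethoxy)phenyl]ethenyl}phenol (E/Z mixture), via phenolate ylide 5 (not isolated)
Conditions: KOtBu (2.2 equiv), THF, 0 °C; then 4, 0 °C → rt; aq. HCl work-up
Reagents that add atoms: none
Why: Wittig olefination, in which two equivalents of base deprotonate the phenol and the benzylic position so that the semi-stabilised ylide should add to the non-enolisable, electron-poor aldehyde.

Step 4
Reactants: 7 2-bromo-5-hydroxybenzaldehyde
Product: 8 5-(benzyloxy)-2-bromobenzaldehyde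
Conditions: BnBr, K2CO3, DMF, rt
Reagents that add atoms: benzyl bromide, BrCc1ccccc1
Why: Williamson ether synthesis on the phenolate installs the ring A protecting group that survives every step up to the final hydrogenolysis.

Step 5
Reactants: 6 3-{2-[3,5-dichloro-4-(methoxymethoxy)phenyl]ethenyl}phenol; 8 5-(benzyloxy)-2-bromobenzaldehyde
Product: 9 5-(benzyloxy)-2-(3-{2-[3,5-dichloro-4-(methoxymethoxy)phenyl]ethenyl}phenoxy)benzaldehyde
Conditions: CuI (10 mol %), N,N-dimethylglycine hydrochloride (30 mol %), Cs2CO3, 1,4-dioxane, 90 °C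
Reagents that add atoms: none
Why: Ullmann diaryl ether synthesis with a monovalent copper catalyst, in which the ortho formyl group activates the C–Br bond of 8 while the aryl chlorides of ring C are inert at this temperature.

Step 6
Reactants: 9 5-(benzyloxy)-2-(3-{2-[3,5-dichloro-4-(methoxymethoxy)phenyl]ethenyl}phenoxy)benzaldehyde
Product: 10 [5-(benzyloxy)-2-(3-{2-[3,5-dichloro-4-(methoxymethoxy)phenyl]ethenyl}phenoxy)phenyl]methanol
Conditions: NaBH4, MeOH–THF, 0 °C
Reagents that add atoms: none
Why: Borohydride reduction of the aryl aldehyde to the benzylic alcohol leaves the alkene, acetal, ethers and aryl chlorides untouched.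

Step 7
Reactants: 10 [5-(benzyloxy)-2-(3-{2-[3,5-dichloro-4-(methoxymethoxy)phenyl]ethenyl}phenoxy)phenyl]methanol
Product: 12 {[5-(benzyloxy)-2-(3-{2-[3,5-dichloro-4-(methoxymethoxy)phenyl]ethenyl}phenoxy)phenyl]methyl}triphenylphosphonium bromide, via benzylic bromide 11 (not isolated)
Conditions: CBr4, PPh3, CH2Cl2, 0 °C → rt; solvent switch; PPh3, toluene, 110 °C
Reagents that add atoms: carbon tetrabromide, BrC(Br)(Br)Br; triphenylphosphine, c1ccc(cc1)P(c1ccccc1)c1ccccc1
Why: Appel bromination followed by SN2 quaternisation of PPh3 is acid-free, so the MOM acetal that HBr-based methods would endanger should survive.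

Step 8
Reactants: 13 3,5-dibromo-4-hydroxybenzaldehyde
Product: 14 3,5-dibromo-4-(methoxymethoxy)benzaldehyde
Conditions: MOMCl, iPr2NEt, CH2Cl2, 0 °C → rt
Reagents that add atoms: chloromethyl methyl ether, COCCl
Why: MOM protection (O-alkylation) prevents the dibromophenolate from deactivating the aldehyde and quenching the ylide in the next step.

Step 9
Reactants: 12 {[5-(benzyloxy)-2-(3-{2-[3,5-dichloro-4-(methoxymethoxy)phenyl]ethenyl}phenoxy)phenyl]methyl}triphenylphosphonium bromide; 14 3,5-dibromo-4-(methoxymethoxy)benzaldehyde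
Product: 15 4-(benzyloxy)-2-{2-[3,5-dibromo-4-(methoxymethoxy)phenyl]ethenyl}-1-(3-{2-[3,5-dichloro-4-(methoxymethoxy)phenyl]ethenyl}phenoxy)benzene (mixture of alkene isomers)
Conditions: K2CO3, 18-crown-6 (cat.), CH2Cl2, reflux
Reagents that add atoms: none
Why: Wittig olefination under solid–liquid phase-transfer conditions uses a carbonate base that cannot exchange or displace the aryl bromides.

Step 10
Reactants: 15 the bis-stilbene
Product: 16 4-(benzyloxy)-2-{2-[3,5-dibromo-4-(methoxymethoxy)phenyl]ethyl}-1-(3-{2-[3,5-dichloro-4-(methoxymethoxy)phenyl]ethyl}phenoxy)benzene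
Conditions: TsNHNH2 (excess, in portions), NaOAc, DME–H2O, reflux
Reagents that add atoms: none
Why: Diimide reduction transfers H2 concertedly to both stilbene double bonds and spares C–Br, C–Cl and the benzyl ether, which catalytic hydrogenation would attack.

Step 11
Reactants: 16 the bis(bibenzyl) bis-MOM ether
Product: 17 2,6-dibromo-4-{2-[5-(benzyloxy)-2-(3-{2-[3,5-dichloro-4-hydroxyphenyl]ethyl}phenoxy)phenyl]ethyl}phenol
Conditions: conc. HCl (cat.), MeOH–THF, 50 °C
Reagents that add atoms: none
Why: Acid-catalysed acetal methanolysis removes both MOM groups from the good-leaving-group halophenols, while benzyl and diaryl ethers are stable to these conditions.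

Step 12
Reactants: 17 the open-chain bis(bibenzyl) diphenol
Product: 19 macrocyclic diaryl ether (ring A benzyl ether, ring B 2-aryloxy-6-bromophenol, ring C 2,6-dichloro-substituted at its ether oxygen), via bromodienone 18 (not isolated)
Conditions: Tl(NO3)3·3H2O (3 equiv), MeOH–THF, ca. 1 mM, −20 → 0 °C; then Zn dust, AcOH, rt
Reagents that add atoms: none
Why: The ring B phenol, the more easily oxidised of the two because bromine lowers the oxidation potential relative to chlorine, binds trivalent thallium and loses two electrons to give a cyclohexadienone cation and TlNO3. The tethered ring C phenol oxygen then adds to one of the two equivalent bromine-bearing ortho carbons to give dienone 18, and zinc reduces its C–Br bond with loss of bromide so that ring B re-aromatises to the 2-aryloxy-6-bromophenol. The closest known reaction type is the thallium trinitrate coupling of ortho,ortho-dihalophenols to diaryl ethers with reductive work-up, which has been used to close macrocyclic diaryl ethers. The 18-membered ring closes end to end by intramolecular C–O bond formation, and high dilution should favour this over oligomerisation. No stereocentre survives, because the sp3 carbon of 18 is racemic and returns to sp2 on reduction. The step needs ring B to be the carbon acceptor and ring C the oxygen donor, which the Br/Cl pattern secures, and C–O coupling at an ortho carbon, which the four ortho halogens, the alkyl-blocked para positions and the inability of the ring A ether to bind thallium secure.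

Step 13
Reactants: 19 the macrocyclic bromo-dichloro benzyl ether
Product: 20 dihydroptychantol A
Conditions: H2 (1 atm), 10% Pd/C, NaOAc, MeOH–EtOAc, rt
Reagents that add atoms: none
Why: Catalytic hydrogenolysis on zerovalent palladium removes the C–Br bond, both C–Cl bonds and the O-benzyl group in one operation, with acetate trapping HBr and HCl without the slowing of debenzylation that amine additives can cause.

**Compound list**

1 | 3-hydroxybenzyl alcohol | OCc1cccc(O)c1 | starting material
2 | (3-hydroxybenzyl)triphenylphosphonium bromide | Oc1cccc(C[P+](c2ccccc2)(c2ccccc2)c2ccccc2)c1.[Br-] | intermediate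
3 | 3,5-dichloro-4-hydroxybenzaldehyde | O=Cc1cc(Cl)c(O)c(Cl)c1 | starting material
4 | 3,5-dichloro-4-(methoxymethoxy)benzaldehyde | O=Cc1cc(Cl)c(OCOC)c(Cl)c1 | intermediate
5 | potassium 3-[(triphenylphosphoranylidene)methyl]phenolate (phenolate ylide, not isolated) | [K+].[O-]c1cccc(C=P(c2ccccc2)(c2ccccc2)c2ccccc2)c1 | intermediate
6 | 3-{2-[3,5-dichloro-4-(methoxymethoxy)phenyl]ethenyl}phenol (E/Z mixture) | Oc1cccc(C=Cc2cc(Cl)c(OCOC)c(Cl)c2)c1 | intermediate
7 | 2-bromo-5-hydroxybenzaldehyde | O=Cc1cc(O)ccc1Br | starting material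
8 | 5-(benzyloxy)-2-bromobenzaldehyde | O=Cc1cc(OCc2ccccc2)ccc1Br | intermediate
9 | 5-(benzyloxy)-2-(3-{2-[3,5-dichloro-4-(methoxymethoxy)phenyl]ethenyl}phenoxy)benzaldehyde (E/Z mixture) | O=Cc1cc(OCc2ccccc2)ccc1Oc1cccc(C=Cc2cc(Cl)c(OCOC)c(Cl)c2)c1 | intermediate
10 | [5-(benzyloxy)-2-(3-{2-[3,5-dichloro-4-(methoxymethoxy)phenyl]ethenyl}phenoxy)phenyl]methanol (E/Z mixture) | OCc1cc(OCc2ccccc2)ccc1Oc1cccc(C=Cc2cc(Cl)c(OCOC)c(Cl)c2)c1 | intermediate
11 | 4-(benzyloxy)-2-(bromomethyl)-1-(3-{2-[3,5-dichloro-4-(methoxymethoxy)phenyl]ethenyl}phenoxy)benzene (benzylic bromide, not isolated) | BrCc1cc(OCc2ccccc2)ccc1Oc1cccc(C=Cc2cc(Cl)c(OCOC)c(Cl)c2)c1 | intermediate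
12 | {[5-(benzyloxy)-2-(3-{2-[3,5-dichloro-4-(methoxymethoxy)phenyl]ethenyl}phenoxy)phenyl]methyl}triphenylphosphonium bromide | [Br-].c1ccc(cc1)[P+](c1ccccc1)(c1ccccc1)Cc1cc(OCc2ccccc2)ccc1Oc1cccc(C=Cc2cc(Cl)c(OCOC)c(Cl)c2)c1 | intermediate
13 | 3,5-dibromo-4-hydroxybenzaldehyde | O=Cc1cc(Br)c(O)c(Br)c1 | starting material
14 | 3,5-dibromo-4-(methoxymethoxy)benzaldehyde | O=Cc1cc(Br)c(OCOC)c(Br)c1 | intermediate
15 | 4-(benzyloxy)-2-{2-[3,5-dibromo-4-(methoxymethoxy)phenyl]ethenyl}-1-(3-{2-[3,5-dichloro-4-(methoxymethoxy)phenyl]ethenyl}phenoxy)benzene (mixture of alkene isomers) | O(Cc1ccccc1)c1ccc(Oc2cccc(C=Cc3cc(Cl)c(OCOC)c(Cl)c3)c2)c(C=Cc2cc(Br)c(OCOC)c(Br)c2)c1 | intermediate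
16 | 4-(benzyloxy)-2-{2-[3,5-dibromo-4-(methoxymethoxy)phenyl]ethyl}-1-(3-{2-[3,5-dichloro-4-(methoxymethoxy)phenyl]ethyl}phenoxy)benzene | O(Cc1ccccc1)c1ccc(Oc2cccc(CCc3cc(Cl)c(OCOC)c(Cl)c3)c2)c(CCc2cc(Br)c(OCOC)c(Br)c2)c1 | intermediate
17 | 2,6-dibromo-4-{2-[5-(benzyloxy)-2-(3-{2-[3,5-dichloro-4-hydroxyphenyl]ethyl}phenoxy)phenyl]ethyl}phenol (open-chain bis(bibenzyl), key-step precursor) | O(Cc1ccccc1)c1ccc(Oc2cccc(CCc3cc(Cl)c(O)c(Cl)c3)c2)c(CCc2cc(Br)c(O)c(Br)c2)c1 | intermediate
18 | macrocyclic 6-aryloxy-2,6-dibromocyclohexa-2,4-dienone (ring B dearomatised, its sp3 carbon carrying Br and the ring C oxygen; racemic; not isolated) | O(Cc1ccccc1)c1ccc2c(c1)CCC1=CC(Br)(Oc3c(Cl)cc(cc3Cl)CCc3cccc(c3)O2)C(=O)C(Br)=C1 | intermediate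
19 | macrocyclic diaryl ether with ring A benzyl ether, one bromine on ring B ortho to its OH, two chlorines on ring C flanking its ether oxygen | O(Cc1ccccc1)c1ccc2c(c1)CCc1cc(Br)c(O)c(c1)Oc1c(Cl)cc(cc1Cl)CCc1cccc(c1)O2 | intermediate
20 | dihydroptychantol A | Oc1ccc2c(c1)CCc1ccc(O)c(c1)Oc1ccc(cc1)CCc1cccc(c1)O2 | target

**Count and risks**

Total step count: 13. Longest linear sequence: 10 steps (steps 1, 3, 5, 6, 7, 9, 10, 11, 12, 13).

Step 12 (most likely to fail). The tethered phenol may lose out to intermolecular coupling (dimers and oligomers), the wrong phenol may be oxidised, or methanol may capture the ring B cation before the ring C oxygen does. The fallback sets out from 2 and 8 and comes back at 20. It closes the same C–O bond by a copper-mediated intramolecular Ullmann etherification between a ring C phenol and a ring B aryl bromide, with no oxidation involved.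
- Ylide 5, made from 2 as in step 3, is condensed with commercial 4-(methoxymethoxy)benzaldehyde to give 3-{2-[4-(methoxymethoxy)phenyl]ethenyl}phenol F1.
- Coupling of this phenol with 8 as in step 5 gives 5-(benzyloxy)-2-(3-{2-[4-(methoxymethoxy)phenyl]ethenyl}phenoxy)benzaldehyde F2.
- NaBH4 gives the benzylic alcohol [5-(benzyloxy)-2-(3-{2-[4-(methoxymethoxy)phenyl]ethenyl}phenoxy)phenyl]methanol F3. CBr4/PPh3 gives the benzylic bromide 4-(benzyloxy)-2-(bromomethyl)-1-(3-{2-[4-(methoxymethoxy)phenyl]ethenyl}phenoxy)benzene F4. PPh3 in toluene gives {[5-(benzyloxy)-2-(3-{2-[4-(methoxymethoxy)phenyl]ethenyl}phenoxy)phenyl]methyl}triphenylphosphonium bromide F5.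
- Wittig reaction with commercial 4-(benzyloxy)-3-bromobenzaldehyde under the conditions of step 9 gives the bis-stilbene 4-(benzyloxy)-2-{2-[4-(benzyloxy)-3-bromophenyl]ethenyl}-1-(3-{2-[4-(methoxymethoxy)phenyl]ethenyl}phenoxy)benzene F6.
- Diimide as in step 10 gives 4-(benzyloxy)-2-{2-[4-(benzyloxy)-3-bromophenyl]ethyl}-1-(3-{2-[4-(methoxymethoxy)phenyl]ethyl}phenoxy)benzene F7.
- HCl in MeOH frees the ring C phenol 4-{2-[3-(4-(benzyloxy)-2-{2-[4-(benzyloxy)-3-bromophenyl]ethyl}phenoxy)phenyl]ethyl}phenol F8.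
- CuI, N,N-dimethylglycine and Cs2CO3 in dioxane at high dilution should displace the bromide ortho to the ring B benzyloxy group and give dihydroptychantol A dibenzyl ether F9.
- H2 over Pd/C then removes both benzyl groups to give 20.

Step 13. The heterogeneous catalyst may be deactivated by halide, or the reduction may stall at the two hindered C–Cl bonds flanking the ring C ether oxygen, leaving partly chlorinated material. The fallback sets out from 19 and comes back at 20. Homogeneous transfer hydrodehalogenation with Pd(allyl)Cl(IPr) (IPr = 1,3-bis(2,6-diisopropylphenyl)imidazol-2-ylidene), NaOtBu and iPrOH at 60 °C reduces hindered aryl chlorides and bromides but not benzyl ethers. It should give dihydroptychantol A ring A benzyl ether F10. BCl3 with pentamethylbenzene in CH2Cl2 at −78 °C then cleaves the benzyl ether to 20.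

Step 5. The coupling may be slow, with competing protodebromination of 8 or base-induced decay of the aldehyde at the temperature the copper catalyst needs. The fallback sets out from 6 and comes back at 9. It replaces copper catalysis with nucleophilic aromatic substitution. Commercial 2-fluoro-5-hydroxybenzaldehyde is benzylated (BnBr, K2CO3, DMF) to 5-(benzyloxy)-2-fluorobenzaldehyde F11. The phenolate of 6 then displaces the fluoride activated by the ortho formyl group (K2CO3, DMF, 120 °C) to give 9.

Further compounds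
F1 | step 12 | 3-{2-[4-(methoxymethoxy)phenyl]ethenyl}phenol (E/Z mixture) | Oc1cccc(C=Cc2ccc(OCOC)cc2)c1
F2 | step 12 | 5-(benzyloxy)-2-(3-{2-[4-(methoxymethoxy)phenyl]ethenyl}phenoxy)benzaldehyde | O=Cc1cc(OCc2ccccc2)ccc1Oc1cccc(C=Cc2ccc(OCOC)cc2)c1
F3 | step 12 | [5-(benzyloxy)-2-(3-{2-[4-(methoxymethoxy)phenyl]ethenyl}phenoxy)phenyl]methanol | OCc1cc(OCc2ccccc2)ccc1Oc1cccc(C=Cc2ccc(OCOC)cc2)c1
F4 | step 12 | 4-(benzyloxy)-2-(bromomethyl)-1-(3-{2-[4-(methoxymethoxy)phenyl]ethenyl}phenoxy)benzene | BrCc1cc(OCc2ccccc2)ccc1Oc1cccc(C=Cc2ccc(OCOC)cc2)c1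
F5 | step 12 | {[5-(benzyloxy)-2-(3-{2-[4-(methoxymethoxy)phenyl]ethenyl}phenoxy)phenyl]methyl}triphenylphosphonium bromide | [Br-].c1ccc(cc1)[P+](c1ccccc1)(c1ccccc1)Cc1cc(OCc2ccccc2)ccc1Oc1cccc(C=Cc2ccc(OCOC)cc2)c1
F6 | step 12 | 4-(benzyloxy)-2-{2-[4-(benzyloxy)-3-bromophenyl]ethenyl}-1-(3-{2-[4-(methoxymethoxy)phenyl]ethenyl}phenoxy)benzene (mixture of alkene isomers) | O(Cc1ccccc1)c1ccc(Oc2cccc(C=Cc3ccc(OCOC)cc3)c2)c(C=Cc2ccc(OCc3ccccc3)c(Br)c2)c1
F7 | step 12 | 4-(benzyloxy)-2-{2-[4-(benzyloxy)-3-bromophenyl]ethyl}-1-(3-{2-[4-(methoxymethoxy)phenyl]ethyl}phenoxy)benzene | O(Cc1ccccc1)c1ccc(Oc2cccc(CCc3ccc(OCOC)cc3)c2)c(CCc2ccc(OCc3ccccc3)c(Br)c2)c1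
F8 | step 12 | 4-{2-[3-(4-(benzyloxy)-2-{2-[4-(benzyloxy)-3-bromophenyl]ethyl}phenoxy)phenyl]ethyl}phenol | O(Cc1ccccc1)c1ccc(Oc2cccc(CCc3ccc(O)cc3)c2)c(CCc2ccc(OCc3ccccc3)c(Br)c2)c1
F9 | step 12 | dihydroptychantol A dibenzyl ether (benzyl on the ring A and ring B oxygens) | O(Cc1ccccc1)c1ccc2c(c1)CCc1ccc(OCc3ccccc3)c(c1)Oc1ccc(cc1)CCc1cccc(c1)O2
F10 | step 13 | dihydroptychantol A ring A benzyl ether | O(Cc1ccccc1)c1ccc2c(c1)CCc1ccc(O)c(c1)Oc1ccc(cc1)CCc1cccc(c1)O2
F11 | step 5 | 5-(benzyloxy)-2-fluorobenzaldehyde | O=Cc1cc(OCc2ccccc2)ccc1F
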